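**Retrosynthetic overview**
1. Feature used: ring A carries at C4 an equatorial CH2OH and an axial CH3 beside the trans A/B fusion (5α-H, 10β-CH3). C9 holds C11 equatorially and ring B holds C7=C8. Together this is the stereochemical print of an all-E 12-hydroxyfarnesyl chain folded chair–chair.
2. Key disconnection: C4–C5 and C9–C10 are cut together. Rings A and B arise in one cation–olefin bicyclisation of an acyclic (2S,3S)-2,3-epoxy alcohol. Its C3–O bond is absent from the target, carries the absolute information, and is deleted afterwards.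
3. The chain ends in a silylalkyne (C1'≡C2') instead of an arene. The C1'–C6' ring is built last around it by Dötz benzannulation, which gives C6'–OH free and C3'–OMe masked, so the two ring oxygens are differentiated from the outset.
4. Endgame: phenol → quinone monoketal (ketal at C3') → hydroxyl-directed asymmetric nucleophilic epoxidation of C1'=C2' → reduction of C6'=O anti to the oxirane → ketal hydrolysis.
5. Order of ring formation: A and B together (step 4), carbocycle C1'–C6' (step 9), oxirane (step 12).

Key step: step 4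

Numbering used throughout, also for acyclic precursors:
- Drimane part: C1–C10; C11 = CH2 on C9; C12 = CH3 on C8; C13 = 4α-CH2OH; C14 = 4β-CH3; C15 = CH3 on C10.
- Oxygenated ring: C1' (bears C11), C2' (oxirane CH), C3' (C=O), C4' (bears C7'H2OH), C5' (=CH), C6' (CHOH).
- The target is (4R,5R,9S,10R,1'S,2'S,6'R).

Assumption: L-(+)-DIPT is taken to direct the peroxide in step 12 to the required face, by analogy with hydroxymethyl-substituted quinone monoketals. D-(−)-DIPT is equally available and is used if the sense of induction is the opposite. Trityl hydroperoxide is treated as a reagent (made from Ph3COH and H2O2).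

**Step 1**
Reactants: 1 (2E,6E)-farnesyl bromide; 2 ethynyltrimethylsilane
Product: 4 trimethyl[(4E,8E)-5,9,13-trimethyltetradeca-4,8,12-trien-1-yn-1-yl]silane, via [(trimethylsilyl)ethynyl]magnesium bromide 3 (not isolated)
Conditions: 2, EtMgBr, THF, 0 → 40 °C; CuBr·SMe2 (10 mol %), then 1, THF, 0 °C → rt
Reagents that add atoms: none
Why: Copper-catalysed SN2 coupling of an alkynyl Grignard reagent with a primary allylic bromide joins the unhindered α-carbon to give the skipped enyne with both E olefins retained, and no stereocentre is formed.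

**Step 2**
Reactants: 4 silyl enyne triene
Product: 5 (2E,6E,10E)-2,6,10-trimethyl-14-(trimethylsilyl)tetradeca-2,6,10-trien-13-yn-1-ol
Conditions: SeO2 (10 mol %), t-BuOOH, salicylic acid (10 mol %), CH2Cl2, 0 °C, stopped at partial conversion (4 recycled)
Reagents that add atoms: tert-butyl hydroperoxide, CC(C)(C)OO (oxygen source, relayed through catalytic selenium dioxide, O=[Se]=O)
Why: Riley allylic oxidation (ene reaction, then [2,3]-shift) attacks the most electron-rich and least hindered terminal isopropylidene group and oxidises only its E methyl group, which fixes the olefin geometry that later becomes the C4 configuration.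

**Step 3**
Reactants: 5 E-allylic alcohol
Product: 6 {(2S,3S)-2-methyl-3-[(3E,7E)-3,7-dimethyl-11-(trimethylsilyl)undeca-3,7-dien-10-yn-1-yl]oxiran-2-yl}methanol (oxirane on C3–C4; CH2OH trans to the chain)
Conditions: Ti(OiPr)4 (10 mol %), L-(+)-DET (12 mol %), t-BuOOH, 4 Å MS, CH2Cl2, −20 °C
Reagents that add atoms: tert-butyl hydroperoxide, CC(C)(C)OO
Why: Sharpless asymmetric epoxidation is bound to the allylic hydroxyl, so only the C3=C4 olefin reacts, and L-(+)-DET gives the (2S,3S)-epoxide of an E-allylic alcohol, which sets C3 (S) and C4 (S).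

**Step 4**
Reactants: 6 (2S,3S)-epoxy alcohol
Product: 8 11-[(trimethylsilyl)ethynyl]drim-7-ene-3β,13-diol (trans-decalin, 5α-H, 9α-H, 10β-CH3, 4β-CH3 axial, 4α-CH2OH equatorial, 3β-OH equatorial, C7=C8), via dichloroaluminium alkoxide of the epoxy alcohol 7 (not isolated)
Conditions: MeAlCl2 (3 equiv), CH2Cl2 (high dilution), −78 °C; aq. Rochelle salt
Reagents that add atoms: none
Why: The first equivalent of MeAlCl2 turns the C13 hydroxyl into the chloroaluminium alkoxide 7 (methane is lost), which chelates the oxirane oxygen, so that the tertiary C4–O bond ionises selectively while C5 of the C5=C10 olefin attacks C4 from the rear, C9 of the C8=C9 olefin attacks the developing C10 cation, and the C8 cation loses the axial 7α-proton. The closest known reaction types are the MeAlCl2-promoted epoxide-initiated cation–olefin polycyclisation of epoxy-polyprenes and the hydroxyl-mediated delivery of Lewis acids to 2,3-epoxy alcohols. Ring A closes by 6-endo opening of the oxirane (C4–C5 bond) and ring B by 6-endo-trig attack (C9–C10 bond), both in one chair–chair array. C3 keeps its configuration, takes the equatorial 3β position and so fixes the absolute sense of folding; C4 is inverted and the E geometry of the former allylic alcohol places C13 equatorial (α) and C14 axial (β); anti addition across the E C5=C10 olefin gives 5α-H/10β-CH3, and the E C8=C9 olefin places C11 equatorial (9α-H). The step needs initiation at one site (secured by the chelate), an uninterrupted cascade (the silylalkyne has no heteroatom and could only close a four- or five-membered ring, whereas an ortho-oxygenated arene would trap C8 as a chroman) and Δ7-selective proton loss (7α-H is axial, aligned with the empty orbital and leads to the trisubstituted olefin, while 9α-H is flanked by quaternary C10 and by C11). The C3–O bond is a temporary control element and is removed in steps 5 and 6.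

**Step 5**
Reactants: 8 3β,13-diol
Product: 9 3β,13-O-thiocarbonyl derivative of 8 (1,3-dioxane-2-thione fused to C3–C4)
Conditions: 1,1'-thiocarbonyldiimidazole, DMAP (cat.), toluene, 90 °C
Reagents that add atoms: 1,1'-thiocarbonyldiimidazole, S=C(n1ccnc1)n1ccnc1
Why: In this thiocarbonyl transfer the primary hydroxyl is acylated first and the equatorial 3β-hydroxyl, gauche to the equatorial CH2O arm, closes an unstrained trans-fused six-membered thionocarbonate without touching any stereocentre.

**Step 6**
Reactants: 9 cyclic thionocarbonate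
Product: 11 11-ethynyldrim-7-en-13-ol, via 13-O-{[(tributylstannyl)sulfanyl]carbonyl}-11-[(trimethylsilyl)ethynyl]drim-7-en-13-ol 10 (not isolated)
Conditions: Bu3SnH (slow addition), AIBN (cat.), toluene, 100 °C; then K2CO3 (cat.), MeOH, rt
Reagents that add atoms: none
Why: In this Barton–McCombie deoxygenation (cyclic thionocarbonate variant) the stannyl radical adds to sulfur much faster than to the hindered silylalkyne, the adduct fragments to the secondary C3 radical rather than the primary neopentyl C13 radical, hydrogen transfer deletes the temporary C3–O bond, and methanolysis frees the C13 hydroxyl and the terminal alkyne in the same flask.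

**Step 7**
Reactants: 12 2-bromoprop-2-en-1-ol
Product: 13 [(2-bromoprop-2-en-1-yl)oxy]triisopropylsilane
Conditions: TIPSCl, imidazole, CH2Cl2, 0 °C → rt
Reagents that add atoms: chlorotriisopropylsilane, CC(C)[Si](Cl)(C(C)C)C(C)C
Why: Standard silylation of a primary alcohol, with the bulky TIPS group chosen because it resists O→C silyl migration in the vinyllithium of the next step.

**Step 8**
Reactants: 13 bromoallyl TIPS ether; 14 hexacarbonylchromium(0)
Product: 17 pentacarbonyl{1-methoxy-2-[(triisopropylsilyloxy)methyl]prop-2-en-1-ylidene}chromium(0), via 3-(triisopropylsilyloxy)prop-1-en-2-yllithium 15 (not isolated), via lithium pentacarbonyl{1-oxido-2-[(triisopropylsilyloxy)methyl]prop-2-en-1-ylidene}chromate 16 (not isolated)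
Conditions: t-BuLi (2 equiv), Et2O, −78 °C; 14, −78 °C → rt; MeOTf, CH2Cl2, 0 °C
Reagents that add atoms: methyl trifluoromethanesulfonate, COS(=O)(=O)C(F)(F)F
Why: Fischer carbene synthesis, that is bromine–lithium exchange, addition of the vinyllithium to a CO ligand and O-methylation of the acyl chromate, as is routine for α-substituted alkenyl complexes.

**Step 9**
Reactants: 11 11-ethynyldrim-7-en-13-ol; 17 alkenyl(methoxy)carbene complex
Product: 19 2-(13-hydroxydrim-7-en-11-yl)-4-methoxy-5-[(triisopropylsilyloxy)methyl]phenol, via its η6-tricarbonylchromium complex 18 (not isolated)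
Conditions: THF (0.1 M), 55 °C, Ar; then air, CH2Cl2, daylight, rt
Reagents that add atoms: none
Why: In the Dötz benzannulation (alkyne insertion, CO insertion, 6π-electrocyclisation, tautomerisation) the substituted carbon of a terminal alkyne ends next to the CO-derived carbon, so C1' carrying C11 lies ortho to the free C6'–OH, the carbene carbon becomes C3'–OMe and its α-carbon becomes C4' with the CH2OTIPS group, and no stereocentre is formed.

**Step 10**
Reactants: 19 TIPS ether
Product: 20 2-(13-hydroxydrim-7-en-11-yl)-5-(hydroxymethyl)-4-methoxyphenol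
Conditions: TBAF, THF, 0 °C, Ar
Reagents that add atoms: none
Why: Fluoride-induced desilylation frees the C7' hydroxyl that must direct the epoxidation, and the olefin and the other hydroxyl groups are inert to fluoride.

**Step 11**
Reactants: 20 4-methoxyphenol
Product: 21 2-(13-hydroxydrim-7-en-11-yl)-5-(hydroxymethyl)-4,4-dimethoxycyclohexa-2,5-dien-1-one (C6'=O, ketal at C3')
Conditions: PhI(OAc)2, MeOH, 0 °C
Reagents that add atoms: methanol, CO
Why: Hypervalent-iodine oxidative dearomatisation of a 4-methoxyphenol in methanol gives the quinone monoketal, and the position of the free phenol dictates that the carbonyl stands at C6' and the ketal at C3'.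

**Step 12**
Reactants: 21 quinone monoketal
Product: 22 (1'R,2'S)-epoxide: 1-(13-hydroxydrim-7-en-11-yl)-4-(hydroxymethyl)-5,5-dimethoxy-7-oxabicyclo[4.1.0]hept-3-en-2-one
Conditions: Ph3COOH, NaHMDS, L-(+)-DIPT, 4 Å MS, toluene, −65 °C
Reagents that add atoms: triphenylmethyl hydroperoxide, OOC(c1ccccc1)(c1ccccc1)c1ccccc1
Why: In this Weitz–Scheffer nucleophilic epoxidation (tartrate-modified, hydroxyl-directed form) the bulky peroxide anion can add only to C2', the sole unsubstituted β-carbon (C4' is blocked by C7'), and the sodium tartrate aggregate anchored on the C7' alkoxide beside the ketal selects the face, which sets C1' (R) and C2' (S) under reagent control.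

**Step 13**
Reactants: 22 epoxy enone
Product: 23 (1'S,2'S,6'R)-epoxy alcohol: 1-(13-hydroxydrim-7-en-11-yl)-4-(hydroxymethyl)-5,5-dimethoxy-7-oxabicyclo[4.1.0]hept-3-en-2-ol, OH anti to the oxirane oxygen
Conditions: NaBH4, CeCl3·7H2O, MeOH, −78 °C
Reagents that add atoms: none
Why: Luche 1,2-reduction under steric approach control, in which the face of C6'=O syn to C11 is blocked by the drimenylmethyl group on the adjacent quaternary C1' while the oxirane oxygen is tied back towards C2', so hydride enters syn to the oxirane and sets C6' (R) with OH cis to C11.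

**Step 14**
Reactants: 23 epoxy alcohol dimethyl ketal
Product: 24 epoxypholamin A (target)
Conditions: PPTS (cat.), acetone–H2O, rt
Reagents that add atoms: water, O
Why: Mild acid hydrolysis of the allylic dimethyl ketal unveils the C3' enone, the electron-poor oxirane and the trisubstituted C7=C8 olefin tolerate these conditions, and no stereocentre is α to an enolisable position that could scramble.

**Compound list**
1 | (2E,6E)-farnesyl bromide | CC(C)=CCC/C(C)=C/CC/C(C)=C/CBr | starting material
2 | ethynyltrimethylsilane | C#C[Si](C)(C)C | starting material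
3 | [(trimethylsilyl)ethynyl]magnesium bromide | C[Si](C)(C)C#C[Mg]Br | intermediate
4 | trimethyl[(4E,8E)-5,9,13-trimethyltetradeca-4,8,12-trien-1-yn-1-yl]silane | CC(C)=CCC/C(C)=C/CC/C(C)=C/CC#C[Si](C)(C)C | intermediate
5 | (2E,6E,10E)-2,6,10-trimethyl-14-(trimethylsilyl)tetradeca-2,6,10-trien-13-yn-1-ol | OC/C(C)=C/CC/C(C)=C/CC/C(C)=C/CC#C[Si](C)(C)C | intermediate
6 | (2S,3S)-2,3-epoxide of 5 | OC[C@]1(C)O[C@H]1CC/C(C)=C/CC/C(C)=C/CC#C[Si](C)(C)C | intermediate
7 | dichloroaluminium alkoxide of 6 | Cl[Al](Cl)OC[C@]1(C)O[C@H]1CC/C(C)=C/CC/C(C)=C/CC#C[Si](C)(C)C | intermediate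
8 | 11-[(trimethylsilyl)ethynyl]drim-7-ene-3β,13-diol | CC1=CC[C@H]2[C@](C)(CO)[C@@H](O)CC[C@]2(C)[C@H]1CC#C[Si](C)(C)C | intermediate
9 | 3β,13-cyclic thionocarbonate of 8 | CC1=CC[C@H]2[C@]3(C)COC(=S)O[C@H]3CC[C@]2(C)[C@H]1CC#C[Si](C)(C)C | intermediate
10 | 13-O-{[(tributylstannyl)sulfanyl]carbonyl}-11-[(trimethylsilyl)ethynyl]drim-7-en-13-ol | CC1=CC[C@H]2[C@](C)(COC(=O)S[Sn](CCCC)(CCCC)CCCC)CCC[C@]2(C)[C@H]1CC#C[Si](C)(C)C | intermediate
11 | 11-ethynyldrim-7-en-13-ol | CC1=CC[C@H]2[C@](C)(CO)CCC[C@]2(C)[C@H]1CC#C | intermediate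
12 | 2-bromoprop-2-en-1-ol | OCC(Br)=C | starting material
13 | [(2-bromoprop-2-en-1-yl)oxy]triisopropylsilane | C=C(Br)CO[Si](C(C)C)(C(C)C)C(C)C | intermediate
14 | hexacarbonylchromium(0) | [Cr].[C-]#[O+].[C-]#[O+].[C-]#[O+].[C-]#[O+].[C-]#[O+].[C-]#[O+] | starting material
15 | 3-(triisopropylsilyloxy)prop-1-en-2-yllithium | [Li]C(=C)CO[Si](C(C)C)(C(C)C)C(C)C | intermediate
16 | lithium acyl(pentacarbonyl)chromate | [Li+].[O-]C(=[Cr])C(=C)CO[Si](C(C)C)(C(C)C)C(C)C.[C-]#[O+].[C-]#[O+].[C-]#[O+].[C-]#[O+].[C-]#[O+] | intermediate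
17 | pentacarbonyl{1-methoxy-2-[(triisopropylsilyloxy)methyl]prop-2-en-1-ylidene}chromium(0) | COC(=[Cr])C(=C)CO[Si](C(C)C)(C(C)C)C(C)C.[C-]#[O+].[C-]#[O+].[C-]#[O+].[C-]#[O+].[C-]#[O+] | intermediate
18 | η6-tricarbonylchromium complex of 19 | CC1=CC[C@H]2[C@](C)(CO)CCC[C@]2(C)[C@H]1Cc1cc(OC)c(CO[Si](C(C)C)(C(C)C)C(C)C)cc1O.[Cr].[C-]#[O+].[C-]#[O+].[C-]#[O+] | intermediate
19 | 2-(13-hydroxydrim-7-en-11-yl)-4-methoxy-5-[(triisopropylsilyloxy)methyl]phenol | CC1=CC[C@H]2[C@](C)(CO)CCC[C@]2(C)[C@H]1Cc1cc(OC)c(CO[Si](C(C)C)(C(C)C)C(C)C)cc1O | intermediate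
20 | 2-(13-hydroxydrim-7-en-11-yl)-5-(hydroxymethyl)-4-methoxyphenol | CC1=CC[C@H]2[C@](C)(CO)CCC[C@]2(C)[C@H]1Cc1cc(OC)c(CO)cc1O | intermediate
21 | quinone monoketal (C6'=O, C3' dimethyl ketal) | CC1=CC[C@H]2[C@](C)(CO)CCC[C@]2(C)[C@H]1CC1=CC(OC)(OC)C(CO)=CC1=O | intermediate
22 | (1'R,2'S)-epoxy enone ketal | CC1=CC[C@H]2[C@](C)(CO)CCC[C@]2(C)[C@H]1C[C@@]12O[C@@H]1C(OC)(OC)C(CO)=CC2=O | intermediate
23 | (1'S,2'S,6'R)-epoxy alcohol ketal | CC1=CC[C@H]2[C@](C)(CO)CCC[C@]2(C)[C@H]1C[C@@]12O[C@@H]1C(OC)(OC)C(CO)=C[C@H]2O | intermediate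
24 | epoxypholamin A | CC1=CC[C@H]2[C@](C)(CO)CCC[C@]2(C)[C@H]1C[C@@]12O[C@@H]1C(=O)C(CO)=C[C@H]2O | target

**Total step count:** 14. **Longest linear sequence:** 12 (steps 1–6 and 9–14).

**Steps most likely to fail**

*Step 4 (key step).* The opened oxirane may collapse by a 1,2-hydride shift to the C3 ketone. The cascade may stop after ring A. The C8 cation may lose a proton unselectively. The fallback moves from the cationic to the radical manifold; it sets out from 6 and returns at 8.
- Compound 6 is silylated (TBSCl, imidazole) to the 13-O-TBS epoxide F1.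
- Cp2TiCl (cat. Cp2TiCl2, Mn, TMSCl/collidine, THF, rt) opens the oxirane homolytically to the C4 radical, which cannot undergo a hydride shift.
- This radical closes both rings 6-endo through the same chair–chair array, with the bulky CH2OTBS arm equatorial and the 3β-O-titanium group fixing the sense of folding.
- The cascade ends by β-hydrogen loss to a single, exocyclic olefin, giving the drim-8(12)-en-3β-ol F2.
- Cobalt-salen/PhSiH3 hydrogen-atom-transfer isomerisation moves the 1,1-disubstituted olefin into the ring to give the drim-7-ene silyl ether F3.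
- HCl in MeOH removes the TBS group and gives 8.

*Step 12.* Facial selection may be poor because the second, remote C13 alkoxide perturbs the sodium tartrate aggregate, or because the chiral decalin is mismatched with the reagent. The fallback replaces reagent control by a covalent auxiliary; it sets out from 21 and returns at 24.
- Compound 21 is transketalised with (2R,4R)-pentane-2,4-diol (BF3·OEt2, DME; the antipode is used if the other face is shielded) to the C2-symmetric spiroketal dienone F4. One of its methyl groups covers one face of C2'.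
- Potassium trityl peroxide (Ph3COOH, KHMDS, THF, −78 → −20 °C) gives the spiroketal epoxide F5.
- Luche reduction gives the spiroketal epoxy alcohol F6.
- Aqueous HF in MeCN hydrolyses the ketal to 24.

*Step 13.* Hydride may be delivered from the face that bears C11, for instance through coordination to a ketal methoxy group, so that the hydroxyl ends syn to the oxirane. The fallback corrects the centre by substitution with inversion; it sets out from 22 and returns at 24.
- Both primary hydroxyls of 22 are silylated (TBSCl, imidazole) to the bis-TBS epoxy enone F7.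
- Reduction gives the 6'-epi alcohol F8.
- Mitsunobu reaction (4-nitrobenzoic acid, PPh3, DIAD) inverts C6' to the 6'R 4-nitrobenzoate F9.
- K2CO3/MeOH gives the bis-TBS epoxy alcohol F10.
- Aqueous HF in MeCN removes both silyl groups and the ketal to give 24.

**Further compounds**
F1 | step 4 | 13-O-TBS ether of 6 | CC(C)(C)[Si](C)(C)OC[C@]1(C)O[C@H]1CC/C(C)=C/CC/C(C)=C/CC#C[Si](C)(C)C
F2 | step 4 | 13-(tert-butyldimethylsilyloxy)-11-[(trimethylsilyl)ethynyl]drim-8(12)-en-3β-ol | C=C1CC[C@H]2[C@](C)(CO[Si](C)(C)C(C)(C)C)[C@@H](O)CC[C@]2(C)[C@H]1CC#C[Si](C)(C)C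
F3 | step 4 | 13-(tert-butyldimethylsilyloxy)-11-[(trimethylsilyl)ethynyl]drim-7-en-3β-ol | CC1=CC[C@H]2[C@](C)(CO[Si](C)(C)C(C)(C)C)[C@@H](O)CC[C@]2(C)[C@H]1CC#C[Si](C)(C)C
F4 | step 12 | (4R,6R)-4,6-dimethyl-1,3-dioxane spiroketal analogue of 21 | CC1=CC[C@H]2[C@](C)(CO)CCC[C@]2(C)[C@H]1CC1=CC2(O[C@H](C)C[C@@H](C)O2)C(CO)=CC1=O
F5 | step 12 | (1'R,2'S)-epoxide of F4 | CC1=CC[C@H]2[C@](C)(CO)CCC[C@]2(C)[C@H]1C[C@@]12O[C@@H]1C1(O[C@H](C)C[C@@H](C)O1)C(CO)=CC2=O
F6 | step 12 | (6'R)-alcohol from F5 | CC1=CC[C@H]2[C@](C)(CO)CCC[C@]2(C)[C@H]1C[C@@]12O[C@@H]1C1(O[C@H](C)C[C@@H](C)O1)C(CO)=C[C@H]2O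
F7 | step 13 | 13,7'-bis-O-TBS ether of 22 | CC1=CC[C@H]2[C@](C)(CO[Si](C)(C)C(C)(C)C)CCC[C@]2(C)[C@H]1C[C@@]12O[C@@H]1C(OC)(OC)C(CO[Si](C)(C)C(C)(C)C)=CC2=O
F8 | step 13 | 6'-epi (6'S) alcohol from F7 | CC1=CC[C@H]2[C@](C)(CO[Si](C)(C)C(C)(C)C)CCC[C@]2(C)[C@H]1C[C@@]12O[C@@H]1C(OC)(OC)C(CO[Si](C)(C)C(C)(C)C)=C[C@@H]2O
F9 | step 13 | (6'R)-4-nitrobenzoate | CC1=CC[C@H]2[C@](C)(CO[Si](C)(C)C(C)(C)C)CCC[C@]2(C)[C@H]1C[C@@]12O[C@@H]1C(OC)(OC)C(CO[Si](C)(C)C(C)(C)C)=C[C@H]2OC(=O)c1ccc(cc1)[N+](=O)[O-]
F10 | step 13 | 13,7'-bis-O-TBS ether of 23 | CC1=CC[C@H]2[C@](C)(CO[Si](C)(C)C(C)(C)C)CCC[C@]2(C)[C@H]1C[C@@]12O[C@@H]1C(OC)(OC)C(CO[Si](C)(C)C(C)(C)C)=C[C@H]2O
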